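The reading was due at 80 min, and before anything else I wanted to know how far this flask could have got by then.

substrate 0.050 M; solid reagent 0.100 M; initiator 0.25 mM; time 80 min

1. how much product there is at 80 min, in percent of the substrate charged
2. the change that raises the amount of product at 80 min, in percent of the substrate charged most ("none" if none brings more than 2 percentage points) (spring / autumn / none)
3. amount of product at 80 min, in percent of the substrate charged, after autumn

- percentages count the substrate that a species holds: one ended chains A counts as two
- for a step with 2 of a species take k times the square, and two of it per event
- solid, in amounts per volume of the solution: solid reagent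
- at the start none of the solid reagent is in solution
- run time (flask): 80 min

    initiator → 2 initiating radical (k1 = 7.2 × 10⁻⁴ s⁻¹)
    substrate + initiating radical → capped initiator + first chain carrier (k2 = 7.8 × 10⁵ L mol⁻¹ s⁻¹)
    coupling partner + first chain carrier → product + second chain carrier (k3 = 48000 L mol⁻¹ s⁻¹)
    substrate + second chain carrier → released group + first chain carrier (k4 = 15000 L mol⁻¹ s⁻¹)
    2 first chain carrier → ended chains A (k5 = 2.5 × 10⁸ L mol⁻¹ s⁻¹)
    2 second chain carrier → ended chains B (k6 = 6 × 10⁷ L mol⁻¹ s⁻¹)
    solid reagent ⇌ coupling partner, rate k7*(cs7 - [coupling partner]) while solid is left; crystals form when [coupling partner] > cs7 (cs7 = 21 mM, k7 = 0.016 s⁻¹)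

Leaving capping aside, substrate falls pseudo-first-order, at 15000 L mol⁻¹ s⁻¹ times the level of the second chain carrier. As an upper mark I took the level at which that carrier's own pairing, at 6 × 10⁷ L mol⁻¹ s⁻¹, takes up the whole radical supply from the initiator, whose half-life is 16 min. That level follows the square root of the initiator left, and the root decays at half the initiator's rate, so the integral up to the reading closes to 1.88. I called this the reach: the natural logarithm of the substrate's fall that the radicals can pay for at best by that time. Neither the coupling partner nor the solid enters it. So my reckoning gave a ceiling and no yield: product of 84.7% of the charge.

The forecast stood below that ceiling: 74% (70% to 78%), with autumn as the better change, giving 81% (77% to 85%), “limited by radical supply”.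

The simulation gave 74.4% for the flask. Spring, the doubled dissolution coefficient, gained 0.85 percentage points; autumn, the doubled solubility, gained 7.6 points and reached 82.0%, so the best change was autumn.

In the flask at 80.0 min, product stood 10 points under the ceiling, and pairs of the second chain carrier made up 47.2% of the pairings behind the ended chains, the rest being pairs of the first chain carrier. In the autumn flask, whose reach is the same 1.88, product stood 2.7 points under that ceiling, at 82.0%.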